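It is easy to take the highest reading of a run for the top of its curve.

- theta: starting material 13 mM (fed, over 20 min); second substrate 26 mM; free enzyme 1.3 µM; the very flask that is asked about, followed so far
- flask: starting material 13 mM (fed, over 20 min); second substrate 26.0 mM; free enzyme 1.3 µM; time 10 h

theta run (percent of the starting material charged)

| time / min | target / % |
|---|---|
| 6.00 | 9.3 |
| 12.0 | 19.0 |
| 30.0 | 34.2 |
| 80.0 | 26.7 |

(standard deviation of a reading: 1 percentage point)

- what was read earlier has a scatter of 1 percentage point, one standard deviation
- percentages count the whole charge, also what has not yet gone in

- time up to 10 h at which target stands highest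
- the amount of target, in percent of the starting material charged, at that time

I bracketed the top of this flask by hand. From below, it stood at least as high as the best reading, 34.2 % at 30.0 min, within the scatter. From above, I drew two straight lines. The early readings rose at 0.206 mM min⁻¹ of target, and the last two fell at 0.0195 mM min⁻¹. The lines crossed after 22.3 min. The early pace held to that time gave 35.4 % of the charge. I call this the corner height: the level where the early rise line meets the late fall line. I expected a rounded top to sit under its corner. The time was looser, so I placed it between that crossing and the reading at 80.0 min.

The forecast gave 35 % at 0.55 h, and said the peak should “lie shortly after feed end”. Its height stood inside my bracket, above the best reading and below the corner height. Its time stood inside too.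

    starting material + target → side product (k = 0.0453 L mol⁻¹ s⁻¹)
    second substrate + loaded enzyme ⇌ second complex (K = 624 L mol⁻¹, k = 1620 L mol⁻¹ s⁻¹)
    second complex → free enzyme + target (k = 4.11 s⁻¹)
    second substrate → decomposed reagent (k = 8.81 × 10⁻⁴ s⁻¹)
    first complex ⇌ loaded enzyme + first product (K = 0.180 M, k = 478 s⁻¹)
    starting material + free enzyme ⇌ first complex (K = 32.0 L mol⁻¹, k = 96000 L mol⁻¹ s⁻¹)

This flask peaked at 0.641 h with 34.5 %. At that time the second substrate stood at 4.50 % of its own charge. The top lay 0.90 percentage points below the corner height, and that height was itself drawn from scattered readings. A neighbour flask had the same recipe but 7.8 × 10⁻⁴ mM of free enzyme. For it I assumed the same crossing time and the same early pace per enzyme, the turnover frequency. Its corner height came to 21.2 %, and that neighbour flask's best was 20.8 %.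

The earlier runs and the new flask are simulated from invented constants, and the scatter is random.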